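**Retrosynthetic overview**

- Feature: in the C1–C10 carbocycle, the C6 oxygen and the C1–C10 oxirane (a masked Z-C1=C10 olefin) face each other across the ring. A transannular C6–C10 bond would turn the ten-membered ring into a cis-fused bicyclo[5.3.0]decane (five-membered ring C6–C7–C8–C9–C10, seven-membered ring C10–C1–C2–C3–C4–C5–C6) with a 1,3-dioxygen pattern O–C6–C10–C1–O.
- Late disconnections: both angelates (acylation at O6 and O11), C4–C5 oxirane (directed by C6–OH), C6 carbinol (chelation-controlled reduction), lactone C8–O–C12 and bond C7–C11 (aldol with methyl pyruvate), C1–C10 oxirane (directed by C8–OH).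
- Key disconnection: Wharton fragmentation of a hydroazulenol C1 mesylate (cleavage of C6–C10) to the (4Z,1(10)Z)-cyclodecadien-6-one. The hydroazulenol comes from (S)-4-silyloxy-2-methylcyclopentenone by reductive aldol (C10–C1) with (Z)-5-iodo-4-methylpent-4-enal and vinyllithium closure (C5–C6).
- Ring order: five-membered carbocycle (purchased) → seven-membered ring (step 7) → ten-membered ring by scission of the shared bond (step 10) → C1–C10 oxirane (step 12) → γ-lactone (step 15) → C4–C5 oxirane (step 17).

Key step: step 10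

Remark on numbering (assumption): germacrane numbering is used for every intermediate. C1–C10 are the ring carbons, C11 the lactone carbinol carbon, C12 the lactone carbonyl, C13 the methyl on C11, C14 the methyl on C10, C15 the methyl on C4.

Remark on the chemistry: the configuration of C10 relative to C8 set in the reductive aldol does not affect the outcome, because C1, C6 and C10 all become trigonal in the key step. Only the C1/C10 relative configuration matters. The aldol product and the bicyclic compounds after it are drawn as the expected major diastereomer.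

**Route**

Step 1
Reactants: 1 propyne; 2 2-(2-bromoethyl)-1,3-dioxolane
Product: 6 2-[(3Z)-4-iodo-3-methylbut-3-en-1-yl]-1,3-dioxolane, via Grignard reagent 3 (not isolated), via alkylcopper 4 (not isolated), via alkenylcopper 5 (not isolated)
Conditions: Mg, THF, 25 °C; CuBr·SMe2, Et2O/Me2S, −45 °C; propyne, −25 °C; I2, −78 → 0 °C
Reagents that add atoms: iodine, II
Why: Normant carbocupration, in which alkylcopper 4 adds syn across propyne with the alkyl group on the internal carbon, and iodinolysis of alkenylcopper 5 with retention fixes the Z geometry (iodine cis to the acetal chain) that later becomes the cis ring olefin C4=C5.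

Step 2
Reactants: 6 2-[(3Z)-4-iodo-3-methylbut-3-en-1-yl]-1,3-dioxolane
Product: 7 (4Z)-5-iodo-4-methylpent-4-enal
Conditions: 1 M HCl, THF, 23 °C
Reagents that add atoms: water, O
Why: Acid-catalysed acetal hydrolysis frees the aldehyde, and the vinyl iodide is inert to dilute aqueous acid.

Step 3
Reactants: 8 (4S)-4-(tert-butyldimethylsilyloxy)cyclopent-2-en-1-one
Product: 9 (4S)-4-(tert-butyldimethylsilyloxy)-2-iodocyclopent-2-en-1-one
Conditions: I2, pyridine, CH2Cl2, 0 → 23 °C
Reagents that add atoms: iodine, II
Why: Johnson α-iodination of an enone (conjugate addition of pyridine, iodination of the enolate, loss of pyridine), which leaves the C8 silyl ether and its stereocenter untouched.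

Step 4
Reactants: 9 (4S)-4-(tert-butyldimethylsilyloxy)-2-iodocyclopent-2-en-1-one
Product: 10 (4S)-4-(tert-butyldimethylsilyloxy)-2-methylcyclopent-2-en-1-one
Conditions: Me4Sn, Pd2(dba)3 (5 mol %), AsPh3, CuI, NMP, 60 °C
Reagents that add atoms: tetramethylstannane, C[Sn](C)(C)C
Why: Stille cross-coupling of the α-iodoenone under neutral conditions (AsPh3 and CuI speed up transmetalation), which avoids base-induced loss of the β-silyloxy group.

Step 5
Reactants: 10 (4S)-4-(tert-butyldimethylsilyloxy)-2-methylcyclopent-2-en-1-one; 7 (4Z)-5-iodo-4-methylpent-4-enal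
Product: 12 (2S,4R)-4-(tert-butyldimethylsilyloxy)-2-[(1S,4Z)-1-hydroxy-5-iodo-4-methylpent-4-en-1-yl]-2-methylcyclopentan-1-one, via lithium enolate 11 (not isolated)
Conditions: LiBH(sBu)3, THF, −78 °C; then 7, −78 °C; pH 7 buffer
Reagents that add atoms: none
Why: Reductive aldol reaction, in which conjugate hydride delivery to the β-unsubstituted enone gives the tetrasubstituted enolate 11 regiospecifically, and this adds to the aldehyde through a Zimmerman–Traxler chair (ring enolate, aldehyde chain equatorial) to set C1 (S) anti to C9 and syn to the C10 methyl, while attack on the enolate face opposite the C8 silyl ether sets C10 (S).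

Step 6
Reactants: 12 the aldol product of step 5
Product: 13 (2S,4R)-4-(tert-butyldimethylsilyloxy)-2-[(1S,4Z)-5-iodo-4-methyl-1-(triethylsilyloxy)pent-4-en-1-yl]-2-methylcyclopentan-1-one
Conditions: Et3SiOTf, 2,6-lutidine, CH2Cl2, −78 °C
Reagents that add atoms: triethylsilyl trifluoromethanesulfonate, CC[Si](CC)(CC)OS(=O)(=O)C(F)(F)F
Why: Silyl triflate protection of the hindered secondary carbinol removes the only acidic proton before the organolithium step and blocks retro-aldol cleavage.

Step 7
Reactants: 13 the C1 triethylsilyl ether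
Product: 15 (2R,3aS,4S,8aS)-2-(tert-butyldimethylsilyloxy)-3a,7-dimethyl-4-(triethylsilyloxy)-2,3,3a,4,5,6-hexahydroazulen-8a(1H)-ol (cis-fused; germacrane C8, C10, C1, C6), via vinyllithium 14 (not isolated)
Conditions: t-BuLi (2.1 equiv), THF, −78 → −40 °C; H2O
Reagents that add atoms: none
Why: Lithium–iodine exchange is faster than attack of t-BuLi on the hindered ketone, and the Z-vinyllithium 14 then adds to the C6 carbonyl (7-exo-trig closure of the seven-membered ring) from the face that carries the C10 side chain, which sets C6 (S) with the hydroxyl cis to the angular methyl.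

Step 8
Reactants: 15 the bicyclic bis-silyl ether
Product: 16 (2R,3aS,4S,8aS)-2-(tert-butyldimethylsilyloxy)-3a,7-dimethyl-2,3,3a,4,5,6-hexahydroazulene-4,8a(1H)-diol
Conditions: PPTS (cat.), MeOH/CH2Cl2, 0 °C
Reagents that add atoms: none
Why: Selective acid-catalysed methanolysis removes the triethylsilyl ether much faster than the tert-butyldimethylsilyl ether, and PPTS at 0 °C is too weak to ionise the tertiary allylic alcohol.

Step 9
Reactants: 16 the C1,C6-diol
Product: 17 (2R,3aS,4S,8aS)-2-(tert-butyldimethylsilyloxy)-8a-hydroxy-3a,7-dimethyl-1,2,3,3a,4,5,6,8a-octahydroazulen-4-yl methanesulfonate (germacrane: C1 mesylate, C6 tertiary hydroxyl, C8 silyl ether)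
Conditions: MsCl, Et3N, CH2Cl2, −20 °C
Reagents that add atoms: methanesulfonyl chloride, CS(=O)(=O)Cl
Why: Sulfonylation through sulfene takes only the secondary C1 hydroxyl, the tertiary C6 hydroxyl being too hindered to react.

Step 10
Reactants: 17 the cis-fused hydroazulenol C1 mesylate
Product: 19 (2Z,6Z,9R)-9-(tert-butyldimethylsilyloxy)-3,7-dimethylcyclodeca-2,6-dien-1-one (germacrane: C6 ketone with Z-C4=C5 and Z-C1=C10 and C8 silyl ether), via potassium alkoxide 18 (not isolated)
Conditions: KOtBu (1.05 equiv), THF, −20 → 0 °C; pH 7 buffer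
Reagents that add atoms: none
Why: Wharton (Grob-type) fragmentation of a cyclic 1,3-diol monosulfonate: KOtBu deprotonates the tertiary C6 hydroxyl, and in alkoxide 18 the oxyanion donates into the C6–C10 bond, which lies anti-periplanar to the C1–O bond of the equatorial mesylate, so that the carbonyl forms, C6–C10 cleaves and methanesulfonate departs in one synchronous event. No ring is closed by bond formation: the C1–C10 carbocycle appears because the bond common to the five- and seven-membered rings is cut, which is a ring expansion by fragmentation. No stereocenter is created; C1, C6 and C10 become trigonal, and only C8, which comes from the chiral cyclopentenone, remains. Because the fragmentation is stereospecific, the C1/C10 relative configuration (mesylate on the same face of the seven-membered ring as C9, opposite the angular methyl) puts C2 and C9 on one side of the new π bond, that is Z, while C4=C5 keeps the cis geometry imposed by the cycloheptene. The step needs fragmentation to outrun E2 loss of the mesylate, oxetane formation and base-induced loss of the C8 silanolate from the product; the quaternary C10, the strain released from the cis-fused bicycle and the use of only 1.05 equiv of base at low temperature with a buffered quench are meant to secure this.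

Step 11
Reactants: 19 the cyclodecadienone silyl ether
Product: 20 (2Z,6Z,9R)-9-hydroxy-3,7-dimethylcyclodeca-2,6-dien-1-one
Conditions: HF·pyridine, pyridine, THF, 0 → 23 °C
Reagents that add atoms: none
Why: Silyl ether cleavage with buffered, weakly acidic fluoride is chosen over basic fluoride so that the β-hydroxy ketone neither dehydrates nor undergoes retro-aldol cleavage, and transannular oxa-Michael addition to the β,β-disubstituted C4 is not expected under these conditions.

Step 12
Reactants: 20 the C8 alcohol
Product: 21 (1R,8R,10S,4Z)-1,10-epoxy-8-hydroxy-4,10-dimethylcyclodec-4-en-6-one (germacrane numbering)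
Conditions: VO(acac)2 (5 mol %), t-BuOOH, CH2Cl2, 0 → 23 °C
Reagents that add atoms: tert-butyl hydroperoxide, CC(C)(C)OO
Why: Hydroxyl-directed epoxidation of a homoallylic alcohol, in which the vanadate ester of the C8 hydroxyl delivers oxygen to the face of the Z-C1=C10 olefin that it can reach and so sets C1 (R) and C10 (S) cis to the C8 oxygen, while the electron-poor C4=C5 enone bond does not react.

Step 13
Reactants: 21 the epoxy alcohol
Product: 22 (1R,8R,10S,4Z)-1,10-epoxy-4,10-dimethyl-8-(triethylsilyloxy)cyclodec-4-en-6-one (germacrane numbering)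
Conditions: Et3SiCl, imidazole, CH2Cl2, 0 °C
Reagents that add atoms: chlorotriethylsilane, CC[Si](CC)(CC)Cl
Why: Standard silylation removes the acidic proton and a chelating alkoxide before enolate formation, and the triethylsilyl group can later be removed without acid.

Step 14
Reactants: 22 the C8 triethylsilyl ether; 23 methyl pyruvate
Product: 25 methyl (2R)-2-hydroxy-2-[(1R,7R,8R,10S,4Z)-1,10-epoxy-4,10-dimethyl-6-oxo-8-(triethylsilyloxy)cyclodec-4-en-7-yl]propanoate (germacrane numbering; 11R), via lithium enolate 24 (not isolated)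
Conditions: LiN(iPr)2, THF, −78 °C; then 23, −78 °C; pH 7 buffer, −78 °C
Reagents that add atoms: none
Why: Kinetic deprotonation of the enone occurs at C7 (cross-conjugated enolate 24), and aldol addition to the ketone carbonyl of pyruvate forms C7–C11, with C7 (R) set by attack on the exposed enolate face anti to the C8 silyl ether and C11 (R) by a lithium-bridged closed transition state in which pyruvate is bound through both carbonyl oxygens, so that the ester lies on the metal side and the methyl points outward.

Step 15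
Reactants: 25 the pyruvate aldol adduct
Product: 27 (1R,7R,8R,10S,11R,4Z)-1,10-epoxy-11-hydroxy-6-oxogermacr-4-en-12,8-olide (trans-fused γ-lactone), via hydroxy ester 26 (not isolated)
Conditions: Bu4NF, AcOH, THF, 0 → 40 °C
Reagents that add atoms: none
Why: Buffered fluoride desilylation frees the C8 hydroxyl, which closes onto the C12 methyl ester (5-exo-trig lactonization), and because C6 is still a ketone no 6,12-lactone can compete and no stereocenter changes.

Step 16
Reactants: 27 the keto lactone
Product: 28 (1R,6R,7R,8R,10S,11R,4Z)-1,10-epoxy-6,11-dihydroxygermacr-4-en-12,8-olide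
Conditions: Zn(BH4)2, Et2O, −30 °C
Reagents that add atoms: none
Why: Chelation-controlled 1,2-reduction of the enone, in which zinc bridges the C6 carbonyl and the cis-disposed C11 hydroxyl and hydride attacks the convex face of this chelate anti to C8, which sets C6 (R here; the descriptor becomes S once C5 carries oxygen) with its hydroxyl syn to the C11 hydroxyl.

Step 17
Reactants: 28 the allylic alcohol
Product: 29 (1R,4R,5S,6S,7R,8R,10S,11R)-1,10:4,5-diepoxy-6,11-dihydroxygermacran-12,8-olide
Conditions: VO(acac)2 (5 mol %), t-BuOOH, CH2Cl2, 0 °C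
Reagents that add atoms: tert-butyl hydroperoxide, CC(C)(C)OO
Why: Hydroxyl-directed epoxidation of the allylic alcohol, which in medium-ring Z-cycloalkenols delivers oxygen cis to the hydroxyl and so sets C4 (R) and C5 (S), the cis oxirane following from the Z olefin.

Step 18
Reactants: 30 angelic acid (two molecules per molecule of anhydride)
Product: 31 angelic anhydride, (Z)-2-methylbut-2-enoic anhydride
Conditions: DCC (0.5 equiv relative to the acid), CH2Cl2, 0 → 23 °C
Reagents that add atoms: angelic acid (second molecule), C/C=C(/C)C(=O)O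
Why: Carbodiimide-mediated dehydration, in which the O-acylisourea formed from one molecule of the acid is attacked by a second molecule of the acid to give the symmetric anhydride under neutral conditions, which leaves the Z geometry intact.

Step 19
Reactants: 29 the diepoxy diol; 31 angelic anhydride
Product: 33 (1R,4R,5S,6S,7S,8R,10S,11R)-6,11-bis[(Z)-2-methylbut-2-enoyloxy]-1,10:4,5-diepoxygermacran-12,8-olide (CNP0219924.2), via dilithium dialkoxide 32 (not isolated)
Conditions: LiN(SiMe3)2 (2.2 equiv), THF, −78 °C; then 31 (3 equiv), −78 → −20 °C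
Reagents that add atoms: none
Why: O-Acylation of the two lithium alkoxides by the symmetric anhydride at low temperature (alkoxide acylation as used for sensitive angelates), where the absence of nucleophilic amine catalysts and of excess base is meant to suppress Z to E isomerization to the tiglate, and no stereocenter is touched.

**Compound list**

1 | propyne | CC#C | starting material
2 | 2-(2-bromoethyl)-1,3-dioxolane | BrCCC1OCCO1 | starting material
3 | [2-(1,3-dioxolan-2-yl)ethyl]magnesium bromide | Br[Mg]CCC1OCCO1 | intermediate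
4 | [2-(1,3-dioxolan-2-yl)ethyl]copper (MgBr2/Me2S complex) | [Cu]CCC1OCCO1 | intermediate
5 | [(1Z)-4-(1,3-dioxolan-2-yl)-2-methylbut-1-en-1-yl]copper | [Cu]/C=C(/C)CCC1OCCO1 | intermediate
6 | 2-[(3Z)-4-iodo-3-methylbut-3-en-1-yl]-1,3-dioxolane | I/C=C(/C)CCC1OCCO1 | intermediate
7 | (4Z)-5-iodo-4-methylpent-4-enal | I/C=C(/C)CCC=O | intermediate
8 | (4S)-4-(tert-butyldimethylsilyloxy)cyclopent-2-en-1-one | O=C1C[C@H](O[Si](C)(C)C(C)(C)C)C=C1 | starting material
9 | (4S)-4-(tert-butyldimethylsilyloxy)-2-iodocyclopent-2-en-1-one | O=C1C[C@H](O[Si](C)(C)C(C)(C)C)C=C1I | intermediate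
10 | (4S)-4-(tert-butyldimethylsilyloxy)-2-methylcyclopent-2-en-1-one | O=C1C[C@H](O[Si](C)(C)C(C)(C)C)C=C1C | intermediate
11 | lithium (4R)-4-(tert-butyldimethylsilyloxy)-2-methylcyclopent-1-en-1-olate | [Li]OC1=C(C)C[C@@H](O[Si](C)(C)C(C)(C)C)C1 | intermediate
12 | (2S,4R)-4-(tert-butyldimethylsilyloxy)-2-[(1S,4Z)-1-hydroxy-5-iodo-4-methylpent-4-en-1-yl]-2-methylcyclopentan-1-one | O=C1C[C@H](O[Si](C)(C)C(C)(C)C)C[C@@]1(C)[C@@H](O)CC/C(C)=C\I | intermediate
13 | (2S,4R)-4-(tert-butyldimethylsilyloxy)-2-[(1S,4Z)-5-iodo-4-methyl-1-(triethylsilyloxy)pent-4-en-1-yl]-2-methylcyclopentan-1-one | O=C1C[C@H](O[Si](C)(C)C(C)(C)C)C[C@@]1(C)[C@@H](O[Si](CC)(CC)CC)CC/C(C)=C\I | intermediate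
14 | (2S,4R)-4-(tert-butyldimethylsilyloxy)-2-[(1S,4Z)-5-lithio-4-methyl-1-(triethylsilyloxy)pent-4-en-1-yl]-2-methylcyclopentan-1-one | O=C1C[C@H](O[Si](C)(C)C(C)(C)C)C[C@@]1(C)[C@@H](O[Si](CC)(CC)CC)CC/C(C)=C\[Li] | intermediate
15 | (2R,3aS,4S,8aS)-2-(tert-butyldimethylsilyloxy)-3a,7-dimethyl-4-(triethylsilyloxy)-2,3,3a,4,5,6-hexahydroazulen-8a(1H)-ol | C[C@@]12C[C@@H](O[Si](C)(C)C(C)(C)C)C[C@]1(O)C=C(C)CC[C@@H]2O[Si](CC)(CC)CC | intermediate
16 | (2R,3aS,4S,8aS)-2-(tert-butyldimethylsilyloxy)-3a,7-dimethyl-2,3,3a,4,5,6-hexahydroazulene-4,8a(1H)-diol | C[C@@]12C[C@@H](O[Si](C)(C)C(C)(C)C)C[C@]1(O)C=C(C)CC[C@@H]2O | intermediate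
17 | (2R,3aS,4S,8aS)-2-(tert-butyldimethylsilyloxy)-8a-hydroxy-3a,7-dimethyl-1,2,3,3a,4,5,6,8a-octahydroazulen-4-yl methanesulfonate | C[C@@]12C[C@@H](O[Si](C)(C)C(C)(C)C)C[C@]1(O)C=C(C)CC[C@@H]2OS(C)(=O)=O | intermediate
18 | potassium C6 alkoxide of 17 | C[C@@]12C[C@@H](O[Si](C)(C)C(C)(C)C)C[C@]1(O[K])C=C(C)CC[C@@H]2OS(C)(=O)=O | intermediate
19 | (2Z,6Z,9R)-9-(tert-butyldimethylsilyloxy)-3,7-dimethylcyclodeca-2,6-dien-1-one | C1/C(C)=C\C(=O)C[C@H](O[Si](C)(C)C(C)(C)C)C/C(C)=C\C1 | intermediate
20 | (2Z,6Z,9R)-9-hydroxy-3,7-dimethylcyclodeca-2,6-dien-1-one | C1/C(C)=C\C(=O)C[C@H](O)C/C(C)=C\C1 | intermediate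
21 | (1R,8R,10S,4Z)-1,10-epoxy-8-hydroxy-4,10-dimethylcyclodec-4-en-6-one (germacrane numbering) | C1/C(C)=C\C(=O)C[C@H](O)C[C@]2(C)O[C@@H]2C1 | intermediate
22 | (1R,8R,10S,4Z)-1,10-epoxy-4,10-dimethyl-8-(triethylsilyloxy)cyclodec-4-en-6-one (germacrane numbering) | C1/C(C)=C\C(=O)C[C@H](O[Si](CC)(CC)CC)C[C@]2(C)O[C@@H]2C1 | intermediate
23 | methyl pyruvate | CC(=O)C(=O)OC | starting material
24 | lithium C6 enolate of 22 (4Z,6E; C5 and C8 cis across C6=C7) | C1/C(C)=C\C(O[Li])=C/[C@H](O[Si](CC)(CC)CC)C[C@]2(C)O[C@@H]2C1 | intermediate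
25 | methyl (2R)-2-hydroxy-2-[(1R,7R,8R,10S,4Z)-1,10-epoxy-4,10-dimethyl-6-oxo-8-(triethylsilyloxy)cyclodec-4-en-7-yl]propanoate | C1/C(C)=C\C(=O)[C@@H]([C@@](C)(O)C(=O)OC)[C@H](O[Si](CC)(CC)CC)C[C@]2(C)O[C@@H]2C1 | intermediate
26 | methyl (2R)-2-hydroxy-2-[(1R,7R,8R,10S,4Z)-1,10-epoxy-8-hydroxy-4,10-dimethyl-6-oxocyclodec-4-en-7-yl]propanoate | C1/C(C)=C\C(=O)[C@@H]([C@@](C)(O)C(=O)OC)[C@H](O)C[C@]2(C)O[C@@H]2C1 | intermediate
27 | (1R,7R,8R,10S,11R,4Z)-1,10-epoxy-11-hydroxy-6-oxogermacr-4-en-12,8-olide | C1/C(C)=C\C(=O)[C@@H]2[C@@H](C[C@]3(C)O[C@@H]3C1)OC(=O)[C@]2(C)O | intermediate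
28 | (1R,6R,7R,8R,10S,11R,4Z)-1,10-epoxy-6,11-dihydroxygermacr-4-en-12,8-olide | C1/C(C)=C\[C@@H](O)[C@@H]2[C@@H](C[C@]3(C)O[C@@H]3C1)OC(=O)[C@]2(C)O | intermediate
29 | (1R,4R,5S,6S,7R,8R,10S,11R)-1,10:4,5-diepoxy-6,11-dihydroxygermacran-12,8-olide | O[C@H]1[C@@H]2[C@@H](C[C@]3(C)O[C@@H]3CC[C@@]3(C)O[C@@H]13)OC(=O)[C@]2(C)O | intermediate
30 | angelic acid, (Z)-2-methylbut-2-enoic acid | C/C=C(/C)C(=O)O | starting material
31 | angelic anhydride | C/C=C(/C)C(=O)OC(=O)/C(C)=C\C | intermediate
32 | dilithium 6,11-dialkoxide of 29 | [Li]O[C@H]1[C@@H]2[C@@H](C[C@]3(C)O[C@@H]3CC[C@@]3(C)O[C@@H]13)OC(=O)[C@]2(C)O[Li] | intermediate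
33 | (1R,4R,5S,6S,7S,8R,10S,11R)-6,11-bis[(Z)-2-methylbut-2-enoyloxy]-1,10:4,5-diepoxygermacran-12,8-olide | C/C=C(/C)C(=O)O[C@H]1[C@@H]2[C@@H](C[C@]3(C)O[C@@H]3CC[C@@]3(C)O[C@@H]13)OC(=O)[C@]2(C)OC(=O)/C(C)=C\C | target

**Step count**

Total: 19 steps. Longest linear sequence: 16 steps (from 8 through steps 3–17 and 19 to 33).

**Three steps most likely to fail**

Step 10 (fragmentation). Three processes may compete: β-elimination of the C8 silyloxy group from the new ketone through its C7 enolate, drift of the Z-enone geometry under base, and E2 loss of the sulfonate. The fallback sets out from 17 and generates the oxyanion without stoichiometric strong base. The tertiary hydroxyl of 17 would be silylated (Me3SiOTf, 2,6-lutidine, CH2Cl2, −78 °C) to give the C6 trimethylsilyl ether of the mesylate F1. Fluoride (Bu4NF, 1.0 equiv, THF, −40 °C) would then unmask the alkoxide, which should fragment at once in a medium that contains no alkoxide base. The route is rejoined at 19.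

Step 14 (pyruvate aldol). Retro-aldol reversal on work-up, proton transfer from pyruvate to the enolate, and poor facial selectivity at the pyruvate carbonyl (C11) are the likely failures. The fallback sets out from 22. The kinetic enolate would be trapped (LiN(iPr)2, Me3SiCl, THF, −78 °C) as the C6 trimethylsilyl enol ether F2. F2 would then be added to methyl pyruvate in a Mukaiyama aldol catalysed by the divalent copper complex from Cu(OTf)2 and (R,R)-2,2'-isopropylidenebis(4-tert-butyl-2-oxazoline) (THF, −78 °C). Pyruvate bound through both carbonyls reacts through an open transition state that is known to favour the syn adduct and puts the choice of the pyruvate face under catalyst control; the (R,R) ligand is expected to give 11R, matched with attack anti to the C8 silyl ether. The product would be the C11 trimethylsilyl ether of the aldol adduct F3, which would go directly into the conditions of step 15, where fluoride removes both silyl groups. The route is rejoined at 27.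

Step 19 (double angeloylation). Incomplete acylation of the hindered tertiary C11 alkoxide, Z to E isomerization of the angeloyl unit to tigloyl, and acyl transfer of the C6 alkoxide onto C12 (translactonization) are the likely failures. The fallback sets out from 29 and builds the Z olefins on the esters instead of transferring them. Both hydroxyls would be esterified with 2-[bis(2,2,2-trifluoroethoxy)phosphoryl]propanoic acid (DCC, CH2Cl2, 23 °C; the phosphonoketene formed in the flask acylates hindered alcohols) to give the 6,11-bis(phosphonopropanoate) F4. A double Still–Gennari olefination with acetaldehyde (KN(SiMe3)2, 18-crown-6, THF, −78 °C) should then give both (Z)-2-methylbut-2-enoates. The route is rejoined at 33.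

**Further compounds**

F1 | step 10 | (2R,3aS,4S,8aS)-2-(tert-butyldimethylsilyloxy)-3a,7-dimethyl-8a-(trimethylsilyloxy)-1,2,3,3a,4,5,6,8a-octahydroazulen-4-yl methanesulfonate | C[C@@]12C[C@@H](O[Si](C)(C)C(C)(C)C)C[C@]1(O[Si](C)(C)C)C=C(C)CC[C@@H]2OS(C)(=O)=O
F2 | step 14 | C6 trimethylsilyl enol ether of 22 (4Z,6E) | C1/C(C)=C\C(O[Si](C)(C)C)=C/[C@H](O[Si](CC)(CC)CC)C[C@]2(C)O[C@@H]2C1
F3 | step 14 | C11 trimethylsilyl ether of 25 | C1/C(C)=C\C(=O)[C@@H]([C@@](C)(O[Si](C)(C)C)C(=O)OC)[C@H](O[Si](CC)(CC)CC)C[C@]2(C)O[C@@H]2C1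
F4 | step 19 | 6,11-bis{2-[bis(2,2,2-trifluoroethoxy)phosphoryl]propanoate} of 29 (phosphonate α-carbons unspecified) | CC(C(=O)O[C@H]1[C@@H]2[C@@H](C[C@]3(C)O[C@@H]3CC[C@@]3(C)O[C@@H]13)OC(=O)[C@]2(C)OC(=O)C(C)P(=O)(OCC(F)(F)F)OCC(F)(F)F)P(=O)(OCC(F)(F)F)OCC(F)(F)F
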